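(The constants are invented, and the outcome is calculated.)

At early times the solid substrate in this flask is pulled two ways, into solution and into quenched substrate, so we set those two rates side by side.

    dissolved substrate + partner → product (k1 = 0.0348 M⁻¹ s⁻¹)
    solid substrate ⇌ dissolved substrate, rate k2*(cs2 - [dissolved substrate]) while solid is left; crystals form when [dissolved substrate] > cs2 (cs2 = 8.8 mM, k2 = 4.34 × 10⁻⁴ s⁻¹)
    solid substrate + protic impurity → quenched substrate (k3 = 0.0602 M⁻¹ s⁻¹)
    crystals ⇌ product, rate k4*(cs4 - [product]) while solid is left; crystals form when [product] > cs4 (cs4 = 0.52 mM, k4 = 0.00551 s⁻¹)

solid substrate 0.050 M; partner 0.0750 M; protic impurity 0.0250 M; time 6.0 h

- what is said of product includes crystals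
- solid substrate, crystals is a solid; its amount is given per volume of the solution
- at the start none of the solid substrate is in solution
- run time (flask): 6.0 h

- noon: doubling the dissolution coefficient of step 2, all else as stated
- summer: doubling the solubility in step 2, all else as stated
- midnight: doubling the dissolution coefficient of step 4, all else as stated
- dusk: doubling the solubility in step 4, all else as stated

- how much product and crystals together there is at 6.0 h, in percent of the solid substrate charged
- the change that raises the amount of product and crystals together at 6.0 h, in percent of the solid substrate charged most ("none" if none brings more than 2 percentage points) (noon / summer / midnight / dusk / none)
- amount of product and crystals together at 6.0 h, in percent of the solid substrate charged, after midnight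

Who gets the solid substrate first? At the charged amounts step 3 consumes it at 271 mM h⁻¹, while step 2 delivers at most 13.7 mM h⁻¹, so step 3 starts about 19.8 times faster than step 2. Step 3 uses one solid substrate for each protic impurity, so we expect nearly all of the protic impurity to react. The solid substrate charged minus the protic impurity charged, 0.0250 M, we call the spare substrate.

Can the spare substrate reach product within the time? At the top rate of step 2, which is the fastest it can go, it needs 1.82 h, which is less than the 6.0 h allowed, and dissolved substrate has a half-life of 0.074 h by step 1 alone at the charged amounts.

Is there enough partner? The charge of 0.0750 M is more than the spare substrate. So we commit to 50.0%. Step 4 moves material between product and crystals, and both are counted, so after midnight we again expect 50.0%. Noon and summer each double the top rate of step 2, yet step 3 still starts ten times faster than that doubled rate, so we expect no change to pass the bar.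

The forecast gives 50.1%, 50.1% after midnight, and none as the best change, reasoning that “the remaining half dissolves and converts completely”.

The simulation gives 50.1%, 50.1% after midnight, and none: noon adds 0.81 percentage points and summer 1.2 points, each under the 2 points bar. This flask ends with 49.9% as quenched substrate and 50.1% as product, crystals counted, and the product already stands at 50.1% after 3.00 h. The neighbour flask with 0.019 M of partner, 0.380 equiv to the solid substrate, keeps the same spare substrate, but its partner is less than that. Partner is there the limiting reagent, so we reckon 38.0% for product and 12.0% of the charge left over. That neighbour flask gives 37.4%, with 1.6% of its partner left and, of its charged solid substrate, still there, solid or dissolved, 13%.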